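# Synthesis plan for CNP0161524.1, (2S)-3'-[(E)-7-hydroxy-3,7-dimethyloct-2-enyl]naringenin (18)

## Structural features

The target 18 is a (2S)-flavanone: a 5,7-dihydroxychroman-4-one (aromatic ring A fused to the dihydropyranone ring C) with a 4-hydroxyphenyl ring B at C2. Ring B carries at C3', next to the 4'-hydroxyl, an (E)-7-hydroxy-3,7-dimethyloct-2-enyl chain, that is, a geranyl group hydrated at its distal alkene. C2 is the only stereocentre and has no stereogenic neighbour, but it is benzylic, bound to the ring oxygen O1 and β to the C4 ketone, and is therefore configurationally fragile. Base opens ring C by retro-oxa-Michael elimination, a free 4'-phenoxide can expel O1 in a quinone-methide fashion, and strong acid can ionise the C2–O1 bond. The second stereo-element is the trisubstituted C2''=C3'' alkene, whose (E) geometry has to be delivered and kept. The tertiary alcohol and the trisubstituted alkene of the chain are acid-labile (cation formation, dehydration, cyclisation onto the neighbouring 4'-OH), and the three phenols are oxidation-prone. The real difficulty is the order of events: ring C must be closed and ring A unmasked under acidic conditions that the chain cannot survive, and the chain must then be attached under conditions that the base-sensitive C2 centre survives. The key step uses the local symmetry of ring A: in a 3,5-dioxygenated phenyl ether the two carbons ortho to O1 (future C4a and C8) are equivalent and activated by all three oxygens, so an acyl electrophile at C4 held by the O1–C2–C3 tether can only form C4–C4a and close ring C.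

## Logic of the disconnections

18 ⇐ 17. The O4'–acetyl bond is cut last. The acetyl group is kept until the end because it blocks the quinone-methide racemisation channel of C2 and keeps ring B electron-poor. The forward step must be a neutral solvolysis, since 18 itself is base-sensitive.

17 ⇐ 14 + 16. The C3'–C1'' bond between ring B and the chain is cut, which divides the molecule into the complete flavanone core and a ten-carbon chain. The cut is placed here because the chain survives neither the ring closure nor the ether cleavage and must enter after both. The polarity is aryl nucleophile (tin in 14) plus allylic electrophile (acetate 16). An η3-allyl palladium complex formed by ionisation of an (E)-allylic acetate keeps its geometry. The opposite polarity (allyl nucleophile onto an aryl halide) passes through a tertiary σ-allyl species in which the alkene geometry is decided anew. The forward step must couple at the primary terminus, in a neutral medium, in the presence of two free phenols and a tertiary alcohol.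

16 ⇐ 15. The C7–O bond is cut (Markovnikov hydration). This takes the chain back to a commodity terpene ester in one step. The forward step must distinguish the distal alkene from the one bearing the allylic acetate.

14 ⇐ 13. The C3'–Sn bond is traced back to C3'–I. The iodide is inert to all earlier steps, whereas a carbon–tin bond would not survive the acids. The forward step must be base-free and tolerate ketone, ester and phenols.

13 ⇐ 12. The two benzyl–oxygen bonds on ring A are restored. Ring A has to be an electron-rich triether during the acylation, and the Lewis acid that removes the benzyl groups would destroy the chain, so this cut comes before the chain is attached. The forward step must avoid C-benzylation of ring A and must not disturb C2 or the acetate.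

12 ⇐ 10 (through 11). The C4–C4a bond is cut, opening ring C. The bicyclic ketone becomes an open-chain acid whose single stereocentre is made separately. Symmetry removes any regiochemical question. The forward step must keep the configuration at C2 in acid, which is why ring B carries the acetoxy and iodo groups and no chain.

10 ⇐ 9. The ester C–O bond of a tert-butyl ester is restored. Acid cleavage avoids hydroxide, which would eliminate the β-aryloxy group and cleave the acetate. The forward step must trap the tert-butyl cation before it attacks ring A.

9 ⇐ 7 + 8. The C2–O1 aryl ether bond is cut, joining the ring A and ring B halves convergently. The stereocentre is transferred by inversion of a carbinol, so 7 needs the (R) configuration. The forward step must be a clean SN2 process without β-elimination.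

7 ⇐ 6 ⇐ 5 ⇐ 2 + 3 (through 4). The C2–H bond is set by enantioselective reduction of ketone 6. Ketone 6 comes from carbinol 5, and 5 from cutting the C2–C3 bond (acetate aldol). The redox relay costs one step but puts the stereocentre under the most dependable catalyst control. The aldol must select the aldehyde over the aryl ester.

2 ⇐ 1. The O–acetyl bond is cut, giving the commercial iodophenol aldehyde.

## Other disconnections considered

Alternative 1: Ring C is cut at three bonds at once, C4a–C4, C4–C3 and O1–C2. In the forward sense the tris-silylated flavone A1 would arise from 2-iodo-3,5-bis(triisopropylsilyloxy)phenol A2, carbon monoxide A3 and the ring B alkyne A4 with PdCl2(PPh3)2 (reduced in the flask to zerovalent palladium) and diethylamine. The sequence is oxidative addition, CO insertion, alkynyl coupling and 6-endo-dig attack of the phenol.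
- In its favour: three bonds are formed in one operation from two fragments of similar size. The medium is not acidic, so the complete side chain can ride on A4. On convergence and on tolerance of the chain this plan is better than the chosen one.
- Against it here: A1 is a flavone, so C2 is planar. The only stereocentre would have to be created afterwards by enantioselective conjugate reduction of the C2=C3 bond in the presence of a trisubstituted alkene, a far less general operation than ketone transfer hydrogenation. Fluoride desilylation would then be run on a base-sensitive flavanone. The iodide of A2 is flanked by two oxygen substituents, hot diethylamine threatens aryl silyl ethers, and 5-exo closure competes.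
- Comparison: regiocontrol is equal in both plans (dictated by the bonds formed). Stereocontrol is clearly weaker. The step count would be similar once reduction and deprotection are added, so nothing is gained.

Alternative 2: Ring A is cut instead (C8a–C8, C5–C6, C7–C8, C4a–C5), and ring C with C2 already in place becomes the platform. Irradiation of the diazo ketone A6 with (triisopropylsilyloxy)ethyne A7 would start Wolff rearrangement, ketene–alkyne [2+2] addition, four-electron ring opening and six-electron closure, to give the 5-hydroxy-7-silyloxy flavanone A5.
- In its favour: the conditions are neutral (light, then mild heat), so the chain is tolerated, which is better than the chosen plan. The oxygen pattern of ring A is delivered regiospecifically and already differentiated, equal to the symmetry argument of the chosen plan. C2 could be set by an asymmetric hetero-Diels–Alder reaction, of comparable quality to the transfer hydrogenation.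
- Against it here: A6 is far from commercial materials. It needs a 6-acyl-2-aryl-dihydropyranone and a diazo transfer or diazomethane acylation, both under conditions in which this vinylogous β-alkoxy ketone can ring-open. The enone and the chain alkene are additional chromophores and reaction partners under irradiation.
- Comparison: the pericyclic cascade is more elegant and equally selective in principle. It has more individual points of failure and is clearly longer, so step economy favours the chosen plan.

Alternative 3: The cut is at C3–C4. The aldehyde A9, which carries the (R)-configured 1-aryl-2-iodoethyl ether (spatially the same centre as C2 of the product), would be treated with a thiazol-2-ylidene made from a 3-benzylthiazolium salt and 1,8-diazabicyclo[5.4.0]undec-7-ene. The carbene-bound acyl anion equivalent displaces the primary iodide in a 6-exo-tet closure to give A8.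
- In its favour: no acid is used, so the chain is tolerated (better). The stereocentre is made beforehand and is not involved in the bond formation (equal to the chosen plan). One final fluoride step would replace two deprotections (equal or slightly better in count).
- Against it here: the amidine base can remove hydrogen iodide from A9, since the C2 hydrogen is benzylic and α to oxygen. The aldehyde is flanked by two ortho oxygens, electron-rich and hindered, so carbene addition is slow. Amidines cleave aryl silyl ethers. The product A8 is base-labile at C2. Making A9 requires a regioselective mono-etherification of a trioxygenated benzaldehyde with a β-halo benzylic unit, which is harder than the etherification of the chosen plan.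
- Comparison: structurally equal in where the stereocentre comes from, mechanistically riskier (elimination against substitution), and not shorter.

Key step: step 7

Remarks on the chemistry, made before the steps:
- Descriptor check: an (R)-carbinol 7, inverted in the etherification, gives (S)-9 and (S)-10, and the same arrangement is (2S) in 12 to 18, the configuration of the target. No structure needed correction. The spatially identical centre of A9 is (R) only because CH2I outranks the aryl group.
- The precursor 10 is kept with the electron-poor ring B (acetoxy, iodo), benzyl ethers on ring A and no side chain. Two points are tightened: the tert-butyl cation is scavenged when 10 is liberated, and the anhydride is used in slight excess only.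
- The aryl–allyl bond is made with tin on the ring and acetate on the chain, for the reason of alkene geometry and neutrality stated above.
- Assumption: 1, 3, 8, 15 and all reagents are purchased, and LiN(i-Pr)2 is used as a commercial solution.

## Route

Step 1
Reactants: 1 4-hydroxy-3-iodobenzaldehyde
Product: 2 4-formyl-2-iodophenyl acetate
Conditions: Ac2O, pyridine, 4-(dimethylamino)pyridine (cat.), CH2Cl2, 0 °C to rt
Reagents that add atoms: acetic anhydride, CC(=O)OC(C)=O
Why: O-acetylation of the phenol by nucleophilic catalysis; the acetyl group later keeps ring B electron-poor, blocks the quinone-methide pathway at C2 and can be removed at neutral pH.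

Step 2
Reactants: 2 4-formyl-2-iodophenyl acetate; 3 tert-butyl acetate
Product: 5 tert-butyl 3-(4-acetoxy-3-iodophenyl)-3-hydroxypropanoate (racemic), via tert-butyl acetate lithium enolate 4 (not isolated)
Conditions: LiN(i-Pr)2 (1.05 equiv), 3 (1.1 equiv), THF, −78 °C; then 2, −78 °C, 20 min; AcOH quench at −78 °C
Reagents that add atoms: none
Why: Acetate aldol addition of a pre-formed lithium ester enolate; at −78 °C with no excess base the aldehyde is attacked much faster than the aryl ester, and the cold acidic quench prevents acyl transfer to the aldolate; the racemic carbinol is only a relay to the ketone.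

Step 3
Reactants: 5 tert-butyl 3-(4-acetoxy-3-iodophenyl)-3-hydroxypropanoate (racemic)
Product: 6 tert-butyl 3-(4-acetoxy-3-iodophenyl)-3-oxopropanoate
Conditions: Dess–Martin periodinane (1.2 equiv), CH2Cl2, rt
Reagents that add atoms: none
Why: Dess–Martin oxidation of a secondary benzylic alcohol to the β-keto ester under near-neutral conditions that leave the aryl acetate, aryl iodide and tert-butyl ester alone.

Step 4
Reactants: 6 tert-butyl 3-(4-acetoxy-3-iodophenyl)-3-oxopropanoate
Product: 7 tert-butyl (3R)-3-(4-acetoxy-3-iodophenyl)-3-hydroxypropanoate
Conditions: [RuCl(p-cymene)((R,R)-TsDPEN)] (1 mol%; TsDPEN = N-(p-toluenesulfonyl)-1,2-diphenylethane-1,2-diamine), HCO2H–Et3N (5:2), CH2Cl2, rt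
Reagents that add atoms: none
Why: Noyori asymmetric transfer hydrogenation of an aryl ketone; the (R,R)-diamine complex of divalent ruthenium should deliver hydride to the face that gives the (R)-benzylic carbinol (aryl recognition by the CH/π contact with the η6-arene), setting the only stereocentre of the route; aryl iodide and esters are inert to this catalyst.

Step 5
Reactants: 7 tert-butyl (3R)-3-(4-acetoxy-3-iodophenyl)-3-hydroxypropanoate; 8 3,5-bis(benzyloxy)phenol
Product: 9 tert-butyl (3S)-3-(4-acetoxy-3-iodophenyl)-3-[3,5-bis(benzyloxy)phenoxy]propanoate
Conditions: PPh3 (1.5 equiv), diisopropyl azodicarboxylate (1.5 equiv), toluene, 0 °C to rt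
Reagents that add atoms: none
Why: Mitsunobu etherification; the phenol is acidic enough to protonate the betaine and displaces the alkoxyphosphonium group by SN2, so (R)-7 becomes (S)-9 with inversion; the electron-poor ring B disfavours an SN1 leak, and low temperature in a non-polar solvent holds back β-elimination.

Step 6
Reactants: 9 tert-butyl (3S)-3-(4-acetoxy-3-iodophenyl)-3-[3,5-bis(benzyloxy)phenoxy]propanoate
Product: 10 (3S)-3-(4-acetoxy-3-iodophenyl)-3-[3,5-bis(benzyloxy)phenoxy]propanoic acid
Conditions: CF3CO2H–CH2Cl2 (1:4), Et3SiH (3 equiv), 0 °C to rt
Reagents that add atoms: none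
Why: Acidolysis of the tert-butyl ester by loss of the tert-butyl cation, which triethylsilane reduces to isobutane before it can alkylate the trioxygenated ring; benzyl ethers, the aryl acetate and the deactivated benzylic ether should tolerate dilute trifluoroacetic acid, and no hydroxide is used that would eliminate the β-aryloxy group.

Step 7
Reactants: 10 (3S)-3-(4-acetoxy-3-iodophenyl)-3-[3,5-bis(benzyloxy)phenoxy]propanoic acid
Product: 12 (2S)-4'-acetoxy-5,7-bis(benzyloxy)-3'-iodoflavanone, via mixed carboxylic trifluoroacetic anhydride 11 (not isolated)
Conditions: (CF3CO)2O (1.3 equiv), CH2Cl2, 0 °C; aq NaHCO3 work-up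
Reagents that add atoms: none
Why: Trifluoroacetic anhydride converts the acid into mixed anhydride 11, whose acyl carbon (or the acylium ion in equilibrium with it) is attacked by the ring A carbon ortho to O1; loss of trifluoroacetate and of the proton of the arenium ion gives the aryl ketone and forms C4–C4a. The closest known reaction type is the intramolecular Friedel–Crafts acylation of 3-aryloxypropanoic acids to chroman-4-ones through trifluoroacetic mixed anhydrides. Ring C closes in a 6-exo-trig mode at the acyl carbon, the carbonyl oxygen staying outside the new ring. No stereocentre is formed; C2 is carried through and none of its bonds takes part. Regiochemistry needs no control, because the two positions ortho to O1 are equivalent, each is ortho or para to all three oxygens, and the tether cannot reach the position para to O1. The selectivity that matters is retention at C2, which requires that the benzylic C2–O1 bond neither ionises nor eliminates: the acetoxy and iodo groups make ring B a poor cation-stabilising group, no strong protic or Lewis acid is present, and the activated ring reacts already at 0 °C. Competing intermolecular C-trifluoroacetylation of ring A is held back by using little more than one equivalent of anhydride, the six-membered intramolecular acylation being faster. The acid-labile side chain is absent by design and enters at the iodide afterwards.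

Step 8
Reactants: 12 (2S)-4'-acetoxy-5,7-bis(benzyloxy)-3'-iodoflavanone
Product: 13 (2S)-4'-acetoxy-5,7-dihydroxy-3'-iodoflavanone
Conditions: BCl3 (5 equiv), pentamethylbenzene (6 equiv), CH2Cl2, −78 to −40 °C; H2O quench
Reagents that add atoms: none
Why: Lewis-acid debenzylation with a non-coordinating cation scavenger, which takes up the benzyl cations and prevents C-benzylation of the phloroglucinol ring; at low temperature the aryl acetate, the aryl iodide and the C2–O1 bond (benzylic to an electron-poor ring) are expected to persist, the 5-O-benzyl group leaving first with chelation to the C4 carbonyl.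

Step 9
Reactants: 13 (2S)-4'-acetoxy-5,7-dihydroxy-3'-iodoflavanone
Product: 14 (2S)-4'-acetoxy-5,7-dihydroxy-3'-(tributylstannyl)flavanone
Conditions: (Bu3Sn)2 (1.5 equiv), Pd(PPh3)4 (5 mol%), 1,4-dioxane, 90 °C
Reagents that add atoms: hexabutylditin, CCCC[Sn](CCCC)(CCCC)[Sn](CCCC)(CCCC)CCCC
Why: Palladium-catalysed stannylation of an aryl iodide with a distannane (oxidative addition to zerovalent palladium, tin–tin transmetalation, reductive elimination); no base is required, so the base-sensitive C2 centre and the acetate are not put at risk.

Step 10
Reactants: 15 geranyl acetate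
Product: 16 (2E)-7-hydroxy-3,7-dimethyloct-2-en-1-yl acetate
Conditions: Co(acac)2 (20 mol%), PhSiH3 (1.2 equiv), O2 (1 atm), THF, rt
Reagents that add atoms: dioxygen, O=O
Why: Mukaiyama hydration (hydrogen-atom transfer from a cobalt hydride, trapping of the tertiary radical by O2, reduction of the peroxide by the silane) gives the Markovnikov tertiary alcohol; the distal alkene is the more electron-rich one, the other being deactivated by the allylic acetate, so with limiting silane it should react selectively and leave the (E)-alkene and the ester untouched.

Step 11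
Reactants: 14 (2S)-4'-acetoxy-5,7-dihydroxy-3'-(tributylstannyl)flavanone; 16 (2E)-7-hydroxy-3,7-dimethyloct-2-en-1-yl acetate
Product: 17 (2S)-4'-acetoxy-5,7-dihydroxy-3'-[(2E)-7-hydroxy-3,7-dimethyloct-2-en-1-yl]flavanone
Conditions: Pd(dba)2 (5 mol%), LiCl (3 equiv), DMF, 40 °C
Reagents that add atoms: none
Why: Stille coupling of an allylic acetate with an arylstannane: zerovalent palladium ionises the acetate to the η3-allyl complex with the (E) arrangement intact, chloride-assisted transmetalation transfers the aryl group, and reductive elimination occurs at the unhindered primary terminus, giving the linear (E) product; the neutral medium protects C2, and O-allylation of the acidic 7-OH, if it occurs, is reversible under the catalyst.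

Step 12
Reactants: 17 (2S)-4'-acetoxy-5,7-dihydroxy-3'-[(2E)-7-hydroxy-3,7-dimethyloct-2-en-1-yl]flavanone
Product: 18 (2S)-5,7-dihydroxy-2-{4-hydroxy-3-[(2E)-7-hydroxy-3,7-dimethyloct-2-en-1-yl]phenyl}chroman-4-one (target)
Conditions: NH4OAc (10 equiv), MeOH, rt
Reagents that add atoms: none
Why: Neutral methanolysis of an aryl acetate promoted by ammonium acetate; aryl esters are cleaved selectively, and the flavanone (base-labile at C2 once the 4'-phenol is free), the tertiary alcohol and the alkene are left untouched.

## Compound list

1 | 4-hydroxy-3-iodobenzaldehyde | O=Cc1ccc(O)c(I)c1 | starting material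
2 | 4-formyl-2-iodophenyl acetate | CC(=O)Oc1ccc(C=O)cc1I | intermediate
3 | tert-butyl acetate | CC(=O)OC(C)(C)C | starting material
4 | tert-butyl acetate lithium enolate | [Li]OC(=C)OC(C)(C)C | intermediate (not isolated)
5 | tert-butyl 3-(4-acetoxy-3-iodophenyl)-3-hydroxypropanoate (racemic) | CC(=O)Oc1ccc(cc1I)C(O)CC(=O)OC(C)(C)C | intermediate
6 | tert-butyl 3-(4-acetoxy-3-iodophenyl)-3-oxopropanoate | CC(=O)Oc1ccc(cc1I)C(=O)CC(=O)OC(C)(C)C | intermediate
7 | tert-butyl (3R)-3-(4-acetoxy-3-iodophenyl)-3-hydroxypropanoate | CC(=O)Oc1ccc(cc1I)[C@H](O)CC(=O)OC(C)(C)C | intermediate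
8 | 3,5-bis(benzyloxy)phenol | Oc1cc(OCc2ccccc2)cc(OCc2ccccc2)c1 | starting material
9 | tert-butyl (3S)-3-(4-acetoxy-3-iodophenyl)-3-[3,5-bis(benzyloxy)phenoxy]propanoate | CC(=O)Oc1ccc(cc1I)[C@@H](Oc1cc(OCc2ccccc2)cc(OCc2ccccc2)c1)CC(=O)OC(C)(C)C | intermediate
10 | (3S)-3-(4-acetoxy-3-iodophenyl)-3-[3,5-bis(benzyloxy)phenoxy]propanoic acid | CC(=O)Oc1ccc(cc1I)[C@@H](Oc1cc(OCc2ccccc2)cc(OCc2ccccc2)c1)CC(=O)O | intermediate
11 | (3S)-3-(4-acetoxy-3-iodophenyl)-3-[3,5-bis(benzyloxy)phenoxy]propanoic trifluoroacetic anhydride | CC(=O)Oc1ccc(cc1I)[C@@H](Oc1cc(OCc2ccccc2)cc(OCc2ccccc2)c1)CC(=O)OC(=O)C(F)(F)F | intermediate (not isolated)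
12 | (2S)-4'-acetoxy-5,7-bis(benzyloxy)-3'-iodoflavanone | CC(=O)Oc1ccc(cc1I)[C@@H]1CC(=O)c2c(OCc3ccccc3)cc(OCc3ccccc3)cc2O1 | intermediate
13 | (2S)-4'-acetoxy-5,7-dihydroxy-3'-iodoflavanone | CC(=O)Oc1ccc(cc1I)[C@@H]1CC(=O)c2c(O)cc(O)cc2O1 | intermediate
14 | (2S)-4'-acetoxy-5,7-dihydroxy-3'-(tributylstannyl)flavanone | CC(=O)Oc1ccc(cc1[Sn](CCCC)(CCCC)CCCC)[C@@H]1CC(=O)c2c(O)cc(O)cc2O1 | intermediate
15 | geranyl acetate | CC(C)=CCC/C(C)=C/COC(C)=O | starting material
16 | (2E)-7-hydroxy-3,7-dimethyloct-2-en-1-yl acetate | CC(=O)OC/C=C(\C)CCCC(C)(C)O | intermediate
17 | (2S)-4'-acetoxy-5,7-dihydroxy-3'-[(2E)-7-hydroxy-3,7-dimethyloct-2-en-1-yl]flavanone | C/C(=C\Cc1cc([C@@H]2CC(=O)c3c(O)cc(O)cc3O2)ccc1OC(C)=O)CCCC(C)(C)O | intermediate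
18 | (2S)-5,7-dihydroxy-2-{4-hydroxy-3-[(2E)-7-hydroxy-3,7-dimethyloct-2-en-1-yl]phenyl}chroman-4-one | C/C(=C\Cc1cc([C@@H]2CC(=O)c3c(O)cc(O)cc3O2)ccc1O)CCCC(C)(C)O | target

## Step count and least certain steps

Total: 12 steps. Longest linear sequence: 11 steps (1 to 18 through steps 1 to 9, 11 and 12). Step 10 is the only side-branch step.

**Step 7 (key step).**
- What may go wrong: partial loss of configuration at C2, by reversible ionisation of the benzylic C2–O1 bond or by acid-promoted elimination and re-addition of the phenol; also intermolecular C-trifluoroacetylation of ring A.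
- Why: the leaving group is a phenol in an acidic medium, and ring A is among the most nucleophilic arenes.
- Fallback (sets out from 2, comes back at 12): ring C would be closed at O1–C2 instead, by an organocatalytic enantioselective oxa-Michael addition.
  - Claisen condensation of methyl 2,4-bis(benzyloxy)-6-hydroxybenzoate F1 with an excess of enolate 4 would give tert-butyl 3-[2,4-bis(benzyloxy)-6-hydroxyphenyl]-3-oxopropanoate F2.
  - Knoevenagel condensation of F2 with 2 (piperidinium acetate, toluene, molecular sieves) would give tert-butyl 3-(4-acetoxy-3-iodophenyl)-2-[2,4-bis(benzyloxy)-6-hydroxybenzoyl]prop-2-enoate F3.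
  - The thiourea made from 9-amino-9-deoxy-epi-quinine and 3,5-bis(trifluoromethyl)phenyl isothiocyanate, or its quinidine-derived pseudoenantiomer, whichever leads to (2S), would induce conjugate addition of the phenol to give tert-butyl (2S)-2-(4-acetoxy-3-iodophenyl)-5,7-bis(benzyloxy)-4-oxochromane-3-carboxylate F4.
  - p-Toluenesulfonic acid in toluene at 80 °C would remove the tert-butyl ester with decarboxylation and return to 12.

**Step 5.**
- What may go wrong: β-elimination of the activated hydroxyl (dehydration) in place of substitution, and some C-alkylation of the ambident phenol.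
- Why: the ester makes the neighbouring CH2 acidic, and the betaine is basic.
- Fallback (sets out from 2, comes back at 10): the ester would be replaced by a vinyl group as a latent carboxyl, which has no acidic α-hydrogen.
  - Asymmetric allylboration of 2 with the B-allyldiisopinocampheylborane antipode prepared from (−)-α-pinene, the one expected to give the (R)-carbinol, with ethanolamine work-up, would give (1R)-1-(4-acetoxy-3-iodophenyl)but-3-en-1-ol F5.
  - Mitsunobu etherification of F5 with 8 would give 4-{(1S)-1-[3,5-bis(benzyloxy)phenoxy]but-3-en-1-yl}-2-iodophenyl acetate F6 with inversion.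
  - Dihydroxylation (OsO4 cat., N-methylmorpholine N-oxide) would give 4-{(1S)-1-[3,5-bis(benzyloxy)phenoxy]-3,4-dihydroxybutyl}-2-iodophenyl acetate F7.
  - NaIO4 would cleave F7 to (3S)-3-(4-acetoxy-3-iodophenyl)-3-[3,5-bis(benzyloxy)phenoxy]propanal F8.
  - Immediate Pinnick oxidation (NaClO2, NaH2PO4, 2-methylbut-2-ene) would give 10.

**Step 9.**
- What may go wrong: reductive loss of iodine, biaryl homocoupling, or protonolysis of the new carbon–tin bond by the acidic 7-OH at 90 °C.
- Why: the iodide is ortho-substituted, and the substrate carries its own proton source.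
- Fallback (sets out from 13, comes back at 17): boron would replace tin.
  - Miyaura borylation of 13 (B2pin2, PdCl2(dppf), KOAc, 1,4-dioxane, 80 °C) would give (2S)-4'-acetoxy-5,7-dihydroxy-3'-(4,4,5,5-tetramethyl-1,3,2-dioxaborolan-2-yl)flavanone F9.
  - Suzuki–Miyaura coupling of F9 with allylic acetate 16 (Pd(PPh3)4, KF, THF–H2O, 50 °C) would give 17. The alkene geometry is again carried by an η3-allyl complex formed by ionisation, at the price of mildly basic conditions.

**Step 11.**
- What may go wrong: slow aryl transfer from the hindered, electron-poor stannane. The η3-allyl complex could then decay by β-hydride elimination, or be captured by oxygen nucleophiles (the ring A phenols, or the tertiary hydroxyl with ether ring closure).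
- Why: the allyl complex is an electrophile that waits for a sluggish transmetalation.
- Fallback (sets out from 13 and 16, comes back at 17): the polarity would be reversed so that no electrophilic allyl species is present.
  - Palladium-catalysed borylation of 16 (B2pin2, Pd(dba)2, DMSO, 50 °C) would give (6E)-2,6-dimethyl-8-(4,4,5,5-tetramethyl-1,3,2-dioxaborolan-2-yl)oct-6-en-2-ol F10.
  - Suzuki–Miyaura coupling of F10 with iodide 13 (PdCl2(dppf), K3PO4, THF–H2O, 50 °C) would give 17.
  - The price is possible erosion of the (E) geometry and of the linear selectivity in the tertiary σ-allyl intermediate, and a basic medium. Separation on silver nitrate-impregnated silica would then be needed.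

## Further compounds

F1 | step 7 | methyl 2,4-bis(benzyloxy)-6-hydroxybenzoate | COC(=O)c1c(O)cc(OCc2ccccc2)cc1OCc1ccccc1
F2 | step 7 | tert-butyl 3-[2,4-bis(benzyloxy)-6-hydroxyphenyl]-3-oxopropanoate | CC(C)(C)OC(=O)CC(=O)c1c(O)cc(OCc2ccccc2)cc1OCc1ccccc1
F3 | step 7 | tert-butyl 3-(4-acetoxy-3-iodophenyl)-2-[2,4-bis(benzyloxy)-6-hydroxybenzoyl]prop-2-enoate | CC(=O)Oc1ccc(C=C(C(=O)OC(C)(C)C)C(=O)c2c(O)cc(OCc3ccccc3)cc2OCc2ccccc2)cc1I
F4 | step 7 | tert-butyl (2S)-2-(4-acetoxy-3-iodophenyl)-5,7-bis(benzyloxy)-4-oxochromane-3-carboxylate | CC(=O)Oc1ccc(cc1I)[C@@H]1C(C(=O)OC(C)(C)C)C(=O)c2c(OCc3ccccc3)cc(OCc3ccccc3)cc2O1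
F5 | step 5 | (1R)-1-(4-acetoxy-3-iodophenyl)but-3-en-1-ol | CC(=O)Oc1ccc(cc1I)[C@H](O)CC=C
F6 | step 5 | 4-{(1S)-1-[3,5-bis(benzyloxy)phenoxy]but-3-en-1-yl}-2-iodophenyl acetate | CC(=O)Oc1ccc(cc1I)[C@@H](Oc1cc(OCc2ccccc2)cc(OCc2ccccc2)c1)CC=C
F7 | step 5 | 4-{(1S)-1-[3,5-bis(benzyloxy)phenoxy]-3,4-dihydroxybutyl}-2-iodophenyl acetate | CC(=O)Oc1ccc(cc1I)[C@@H](Oc1cc(OCc2ccccc2)cc(OCc2ccccc2)c1)CC(O)CO
F8 | step 5 | (3S)-3-(4-acetoxy-3-iodophenyl)-3-[3,5-bis(benzyloxy)phenoxy]propanal | CC(=O)Oc1ccc(cc1I)[C@@H](Oc1cc(OCc2ccccc2)cc(OCc2ccccc2)c1)CC=O
F9 | step 9 | (2S)-4'-acetoxy-5,7-dihydroxy-3'-(4,4,5,5-tetramethyl-1,3,2-dioxaborolan-2-yl)flavanone | CC(=O)Oc1ccc(cc1B1OC(C)(C)C(C)(C)O1)[C@@H]1CC(=O)c2c(O)cc(O)cc2O1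
F10 | step 11 | (6E)-2,6-dimethyl-8-(4,4,5,5-tetramethyl-1,3,2-dioxaborolan-2-yl)oct-6-en-2-ol | CC(C)(O)CCC/C(C)=C/CB1OC(C)(C)C(C)(C)O1
A1 | alternative 1 | 5,7-bis(triisopropylsilyloxy)-2-{3-[(2E)-7-hydroxy-3,7-dimethyloct-2-en-1-yl]-4-(triisopropylsilyloxy)phenyl}chromen-4-one | C/C(=C\Cc1cc(-c2cc(=O)c3c(O[Si](C(C)C)(C(C)C)C(C)C)cc(O[Si](C(C)C)(C(C)C)C(C)C)cc3o2)ccc1O[Si](C(C)C)(C(C)C)C(C)C)CCCC(C)(C)O
A2 | alternative 1 | 2-iodo-3,5-bis(triisopropylsilyloxy)phenol | Oc1cc(O[Si](C(C)C)(C(C)C)C(C)C)cc(O[Si](C(C)C)(C(C)C)C(C)C)c1I
A3 | alternative 1 | carbon monoxide | [C-]#[O+]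
A4 | alternative 1 | (6E)-8-[5-ethynyl-2-(triisopropylsilyloxy)phenyl]-2,6-dimethyloct-6-en-2-ol | C#Cc1ccc(O[Si](C(C)C)(C(C)C)C(C)C)c(C/C=C(\C)CCCC(C)(C)O)c1
A5 | alternative 2 | (2S)-5-hydroxy-7-(triisopropylsilyloxy)-2-{3-[(2E)-3,7-dimethyl-7-(triethylsilyloxy)oct-2-en-1-yl]-4-(triisopropylsilyloxy)phenyl}chroman-4-one | C/C(=C\Cc1cc([C@@H]2CC(=O)c3c(O)cc(O[Si](C(C)C)(C(C)C)C(C)C)cc3O2)ccc1O[Si](C(C)C)(C(C)C)C(C)C)CCCC(C)(C)O[Si](CC)(CC)CC
A6 | alternative 2 | (2S)-6-(diazoacetyl)-2-{3-[(2E)-3,7-dimethyl-7-(triethylsilyloxy)oct-2-en-1-yl]-4-(triisopropylsilyloxy)phenyl}-2,3-dihydro-4H-pyran-4-one | C/C(=C\Cc1cc([C@@H]2CC(=O)C=C(C(=O)C=[N+]=[N-])O2)ccc1O[Si](C(C)C)(C(C)C)C(C)C)CCCC(C)(C)O[Si](CC)(CC)CC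
A7 | alternative 2 | (triisopropylsilyloxy)ethyne | C#CO[Si](C(C)C)(C(C)C)C(C)C
A8 | alternative 3 | (2S)-5,7-bis(triisopropylsilyloxy)-2-{3-[(2E)-3,7-dimethyl-7-(triethylsilyloxy)oct-2-en-1-yl]-4-(triisopropylsilyloxy)phenyl}chroman-4-one | C/C(=C\Cc1cc([C@@H]2CC(=O)c3c(O[Si](C(C)C)(C(C)C)C(C)C)cc(O[Si](C(C)C)(C(C)C)C(C)C)cc3O2)ccc1O[Si](C(C)C)(C(C)C)C(C)C)CCCC(C)(C)O[Si](CC)(CC)CC
A9 | alternative 3 | 2-{(1R)-1-[3-((2E)-3,7-dimethyl-7-(triethylsilyloxy)oct-2-en-1-yl)-4-(triisopropylsilyloxy)phenyl]-2-iodoethoxy}-4,6-bis(triisopropylsilyloxy)benzaldehyde | C/C(=C\Cc1cc([C@@H](Oc2cc(O[Si](C(C)C)(C(C)C)C(C)C)cc(O[Si](C(C)C)(C(C)C)C(C)C)c2C=O)CI)ccc1O[Si](C(C)C)(C(C)C)C(C)C)CCCC(C)(C)O[Si](CC)(CC)CC
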